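The naphthalene is cut through ring B. Read with the C1 aryl group as a former phenol oxygen, ring B (aryl at C1, catechol-benzyl at C2, oxygen at C3, hydrogen at C4, fused to ring A through C4a–C8a) is a 2-alkylresorcinol, the signature of a ketene–siloxyalkyne benzannulation. In one photochemical-thermal operation an aryl diazomethyl ketone carrying ring A and a triisopropylsiloxyalkyne carrying the benzyl arm should deliver the 2-benzyl-3-siloxy-1-naphthol, forming C1–C2, C3–C4 and C1–C8a. The free C1 hydroxyl then serves as a triflate handle for Suzuki attachment of ring C, and desilylation plus hydrogenolysis unmask the target.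

Key step: step 9

Remark: locants C1 to C8a refer to the naphthalene numbered so that C1 carries ring C, C2 the benzyl group and C3 the hydroxyl. The C1–ring C biaryl axis is not defined in the target and is left uncontrolled. The target has no stereocentres.

**Fragment 1 (ring A)**

Step 1
Reactants: 1 2,6-dimethoxyphenol
Product: 2 2-(benzyloxy)-1,3-dimethoxybenzene
Conditions: BnBr, K2CO3, DMF, rt
Reagents that add atoms: benzyl bromide, BrCc1ccccc1
Why: Williamson etherification of the acidic, doubly ortho-substituted phenoxide with a reactive benzylic halide should be clean, and the benzyl ether later tolerates organolithium, photochemical and cross-coupling conditions before leaving by hydrogenolysis.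

Step 2
Reactants: 2 2-(benzyloxy)-1,3-dimethoxybenzene
Product: 3 3-(benzyloxy)-1-bromo-2,4-dimethoxybenzene
Conditions: NBS (1 equiv), MeCN, 0 °C to rt
Reagents that add atoms: N-bromosuccinimide, O=C1CCC(=O)N1Br
Why: Electrophilic aromatic bromination should go to C4 (equivalent to C6), the position ortho to one methoxy group and para to the other, because the flanked benzyloxy group is twisted out of conjugation and activates C5 only weakly, while one equivalent of NBS limits dibromination.

Step 3
Reactants: 3 3-(benzyloxy)-1-bromo-2,4-dimethoxybenzene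
Product: 6 3-(benzyloxy)-2,4-dimethoxybenzoic acid, via aryllithium 4 (not isolated), via lithium carboxylate 5 (not isolated)
Conditions: n-BuLi, THF, −78 °C; CO2; aq HCl
Reagents that add atoms: carbon dioxide, O=C=O
Why: Bromine–lithium exchange is faster at −78 °C than deprotonation or attack on the ethers, and carboxylation of the aryllithium with CO2 followed by acidification gives the benzoic acid.

Step 4
Reactants: 6 3-(benzyloxy)-2,4-dimethoxybenzoic acid
Product: 8 1-[3-(benzyloxy)-2,4-dimethoxyphenyl]-2-diazoethan-1-one, via acid chloride 7 (not isolated)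
Conditions: (COCl)2, cat. DMF, CH2Cl2, 0 °C to rt, evaporate; CH2N2 (excess), Et2O, 0 °C
Reagents that add atoms: diazomethane, C=[N+]=[N-]
Why: Acid chloride formation under Vilsmeier-type catalysis followed by acylation of diazomethane (the first stage of an Arndt–Eistert sequence) gives the diazomethyl ketone, the excess diazomethane consuming the HCl so that no chloromethyl ketone forms.

**Fragment 2 (benzyl arm and siloxyalkyne)**

Step 5
Reactants: 9 3,4-bis(benzyloxy)benzaldehyde
Product: 10 [3,4-bis(benzyloxy)phenyl]methanol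
Conditions: NaBH4, MeOH/THF, 0 °C
Reagents that add atoms: none
Why: Borohydride reduction of an aromatic aldehyde to the benzylic alcohol is chemoselective and leaves the benzyl ethers untouched.

Step 6
Reactants: 10 [3,4-bis(benzyloxy)phenyl]methanol
Product: 11 1,2-bis(benzyloxy)-4-(bromomethyl)benzene
Conditions: PBr3, CH2Cl2, 0 °C
Reagents that add atoms: phosphorus tribromide, BrP(Br)Br
Why: Nucleophilic substitution of the activated benzylic alcohol by bromide via its phosphite ester should be fast at 0 °C, and the electron-rich bromide is used crude without storage.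

Step 7
Reactants: 11 1,2-bis(benzyloxy)-4-(bromomethyl)benzene
Product: 12 1,2-bis(benzyloxy)-4-(prop-2-yn-1-yl)benzene
Conditions: HC≡CMgBr (excess), CuBr (cat.), THF, 0 to 50 °C; cold aq NH4Cl
Reagents that add atoms: ethynylmagnesium bromide, C#C[Mg]Br
Why: Copper-catalysed cross-coupling of an alkynyl Grignard reagent with a benzylic bromide forms the sp–sp3 bond, an excess of the acetylide suppressing double benzylation and a cold neutral quench avoiding base-induced isomerization to the allene.

Step 8
Reactants: 12 1,2-bis(benzyloxy)-4-(prop-2-yn-1-yl)benzene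
Product: 15 ({3-[3,4-bis(benzyloxy)phenyl]prop-1-yn-1-yl}oxy)triisopropylsilane, via lithium acetylide 13 (not isolated), via lithium ynolate 14 (not isolated)
Conditions: LiN(SiMe3)2, THF, −78 °C; t-BuOOLi (from t-BuOOH and LiN(SiMe3)2), −78 to 0 °C; TIPSOTf, −78 °C
Reagents that add atoms: tert-butyl hydroperoxide (used as its lithium salt), CC(C)(C)OO; triisopropylsilyl trifluoromethanesulfonate, CC(C)[Si](C(C)C)(C(C)C)OS(=O)(=O)C(F)(F)F
Why: Deprotonation gives the lithium acetylide, which is oxidized at carbon by electrophilic oxygen transfer from lithium tert-butyl peroxide to the lithium ynolate, and the hard, bulky silyl triflate then silylates the ambident ynolate at oxygen to give a siloxyalkyne stabilized by the triisopropylsilyl group (ynolate oxidation and O-silylation).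

**Key step and end game**

Step 9
Reactants: 8 1-[3-(benzyloxy)-2,4-dimethoxyphenyl]-2-diazoethan-1-one and 15 ({3-[3,4-bis(benzyloxy)phenyl]prop-1-yn-1-yl}oxy)triisopropylsilane
Product: 20 6-(benzyloxy)-2-[3,4-bis(benzyloxy)benzyl]-5,7-dimethoxy-3-[(triisopropylsilyl)oxy]naphthalen-1-ol, via arylketene 16 (not isolated), via cyclobutenone 17 (not isolated), via dienylketene 18 (not isolated), via cyclohexadienone 19 (not isolated)
Conditions: hν (300 nm), degassed ClCH2CH2Cl, rt; then 80 °C
Reagents that add atoms: none
Why: Light expels N2 from 8 and ring A migrates (Wolff rearrangement) to give arylketene 16, whose carbonyl carbon is attacked by the nucleophilic, benzyl-bearing carbon of the polarized siloxyalkyne in a [2+2] cycloaddition that forms C1–C2 and C3–C4 of cyclobutenone 17. Four-electron conrotatory opening of 17, reversible on heating, gives dienylketene 18, and six-electron disrotatory electrocyclization of its ketene carbon onto the ortho carbon of ring A forms C1–C8a and closes ring B as cyclohexadienone 19, which tautomerizes to naphthol 20. The closest known reaction type is the Danheiser benzannulation in its second-generation form, in which aryl diazomethyl ketones and triisopropylsiloxyalkynes give 3-siloxy-1-naphthols. Ring B is the only ring closed, by electrocyclization and aromatization, and no stereocentre remains because C4 of 17 and C8a of 19 are transient. Two regiochemical choices are needed: the polarization of the ynol ether places the benzyl group at C2 and the siloxy group at C3, and of the two ortho carbons of ring A only the hydrogen-bearing one can aromatize after closure, the methoxy-bearing one closing reversibly to a dead end, which fixes the 5,6,7-oxygenation pattern. The ring A ether groups make the ketene and the aryl terminus electron-rich, and the cascade leaves the C1 hydroxyl free against the C3 silyl ether for selective triflation.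

Step 10
Reactants: 20 6-(benzyloxy)-2-[3,4-bis(benzyloxy)benzyl]-5,7-dimethoxy-3-[(triisopropylsilyl)oxy]naphthalen-1-ol
Product: 21 6-(benzyloxy)-2-[3,4-bis(benzyloxy)benzyl]-5,7-dimethoxy-3-[(triisopropylsilyl)oxy]naphthalen-1-yl trifluoromethanesulfonate
Conditions: Tf2O, pyridine, CH2Cl2, 0 °C
Reagents that add atoms: trifluoromethanesulfonic anhydride, O=S(=O)(OS(=O)(=O)C(F)(F)F)C(F)(F)F
Why: Sulfonylation of the only free hydroxyl with triflic anhydride and pyridine turns the C1 oxygen into a cross-coupling leaving group while the C3 oxygen stays masked as the silyl ether, freshly prepared 20 being used because the electron-rich naphthol is air-sensitive.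

Step 11
Reactants: 22 4-bromo-3-methoxyphenol
Product: 23 4-(benzyloxy)-1-bromo-2-methoxybenzene
Conditions: BnBr, K2CO3, DMF, rt
Reagents that add atoms: benzyl bromide, BrCc1ccccc1
Why: Williamson etherification protects the future ring C hydroxyl as a benzyl ether that is removed together with the others in the last step.

Step 12
Reactants: 23 4-(benzyloxy)-1-bromo-2-methoxybenzene
Product: 26 [4-(benzyloxy)-2-methoxyphenyl]boronic acid, via aryllithium 24 (not isolated), via lithium borate 25 (not isolated)
Conditions: n-BuLi, THF, −78 °C; B(OiPr)3, −78 °C to rt; aq HCl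
Reagents that add atoms: triisopropyl borate, CC(C)OB(OC(C)C)OC(C)C; water, O
Why: Bromine–lithium exchange followed by trapping of the aryllithium with triisopropyl borate gives the ate complex, whose acidic hydrolysis releases the boronic acid (lithiation–borylation).

Step 13
Reactants: 21 6-(benzyloxy)-2-[3,4-bis(benzyloxy)benzyl]-5,7-dimethoxy-3-[(triisopropylsilyl)oxy]naphthalen-1-yl trifluoromethanesulfonate and 26 [4-(benzyloxy)-2-methoxyphenyl]boronic acid
Product: 27 6-(benzyloxy)-1-[4-(benzyloxy)-2-methoxyphenyl]-2-[3,4-bis(benzyloxy)benzyl]-5,7-dimethoxy-3-[(triisopropylsilyl)oxy]naphthalene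
Conditions: Pd(OAc)2 (cat.), SPhos, K3PO4, toluene/H2O, 90 °C; 26 in excess
Reagents that add atoms: none
Why: In this Suzuki–Miyaura coupling, zerovalent palladium formed in situ and ligated by the bulky, electron-rich biarylphosphine SPhos inserts into the hindered C1–OTf bond and promotes reductive elimination of the tri-ortho-substituted biaryl, an excess of the boronic acid compensating for protodeboronation, and the new biaryl axis is not controlled.

Step 14
Reactants: 27 6-(benzyloxy)-1-[4-(benzyloxy)-2-methoxyphenyl]-2-[3,4-bis(benzyloxy)benzyl]-5,7-dimethoxy-3-[(triisopropylsilyl)oxy]naphthalene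
Product: 28 6-(benzyloxy)-1-[4-(benzyloxy)-2-methoxyphenyl]-2-[3,4-bis(benzyloxy)benzyl]-5,7-dimethoxynaphthalen-3-ol
Conditions: Bu4NF, THF, 0 °C
Reagents that add atoms: none
Why: Fluoride-induced cleavage of the aryl silyl ether (desilylation) is driven by the strong Si–F bond and leaves benzyl and methyl ethers untouched.

Step 15
Reactants: 28 6-(benzyloxy)-1-[4-(benzyloxy)-2-methoxyphenyl]-2-[3,4-bis(benzyloxy)benzyl]-5,7-dimethoxynaphthalen-3-ol
Product: 29 CNP0000244.0, 2-(3,4-dihydroxybenzyl)-1-(4-hydroxy-2-methoxyphenyl)-5,7-dimethoxynaphthalene-3,6-diol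
Conditions: H2 (1 atm), Pd/C, EtOAc/MeOH, rt; filtration and concentration under argon
Reagents that add atoms: none
Why: Catalytic hydrogenolysis cleaves the four benzylic C–O bonds under conditions that spare the methyl ethers, the naphthalene and the diarylmethane C–C bonds, and the air-sensitive polyphenol is kept under inert gas.

**Compound list**

1 | 2,6-dimethoxyphenol | COc1cccc(OC)c1O | starting material
2 | 2-(benzyloxy)-1,3-dimethoxybenzene | COc1cccc(OC)c1OCc1ccccc1 | intermediate
3 | 3-(benzyloxy)-1-bromo-2,4-dimethoxybenzene | COc1ccc(Br)c(OC)c1OCc1ccccc1 | intermediate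
4 | [3-(benzyloxy)-2,4-dimethoxyphenyl]lithium | [Li]c1ccc(OC)c(OCc2ccccc2)c1OC | intermediate
5 | lithium 3-(benzyloxy)-2,4-dimethoxybenzoate | [Li+].[O-]C(=O)c1ccc(OC)c(OCc2ccccc2)c1OC | intermediate
6 | 3-(benzyloxy)-2,4-dimethoxybenzoic acid | COc1ccc(C(=O)O)c(OC)c1OCc1ccccc1 | intermediate
7 | 3-(benzyloxy)-2,4-dimethoxybenzoyl chloride | COc1ccc(C(Cl)=O)c(OC)c1OCc1ccccc1 | intermediate
8 | 1-[3-(benzyloxy)-2,4-dimethoxyphenyl]-2-diazoethan-1-one | COc1ccc(C(=O)C=[N+]=[N-])c(OC)c1OCc1ccccc1 | intermediate
9 | 3,4-bis(benzyloxy)benzaldehyde | O=Cc1ccc(OCc2ccccc2)c(OCc2ccccc2)c1 | starting material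
10 | [3,4-bis(benzyloxy)phenyl]methanol | OCc1ccc(OCc2ccccc2)c(OCc2ccccc2)c1 | intermediate
11 | 1,2-bis(benzyloxy)-4-(bromomethyl)benzene | BrCc1ccc(OCc2ccccc2)c(OCc2ccccc2)c1 | intermediate
12 | 1,2-bis(benzyloxy)-4-(prop-2-yn-1-yl)benzene | C#CCc1ccc(OCc2ccccc2)c(OCc2ccccc2)c1 | intermediate
13 | {3-[3,4-bis(benzyloxy)phenyl]prop-1-yn-1-yl}lithium | [Li]C#CCc1ccc(OCc2ccccc2)c(OCc2ccccc2)c1 | intermediate
14 | lithium 3-[3,4-bis(benzyloxy)phenyl]prop-1-yn-1-olate | [Li+].[O-]C#CCc1ccc(OCc2ccccc2)c(OCc2ccccc2)c1 | intermediate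
15 | ({3-[3,4-bis(benzyloxy)phenyl]prop-1-yn-1-yl}oxy)triisopropylsilane | CC(C)[Si](C(C)C)(C(C)C)OC#CCc1ccc(OCc2ccccc2)c(OCc2ccccc2)c1 | intermediate
16 | 2-[3-(benzyloxy)-2,4-dimethoxyphenyl]ethen-1-one (arylketene) | O=C=Cc1ccc(OC)c(OCc2ccccc2)c1OC | intermediate
17 | 4-[3-(benzyloxy)-2,4-dimethoxyphenyl]-2-[3,4-bis(benzyloxy)benzyl]-3-[(triisopropylsilyl)oxy]cyclobut-2-en-1-one (racemic) | O=C1C(Cc2ccc(OCc3ccccc3)c(OCc3ccccc3)c2)=C(O[Si](C(C)C)(C(C)C)C(C)C)C1c1ccc(OC)c(OCc2ccccc2)c1OC | intermediate
18 | 4-[3-(benzyloxy)-2,4-dimethoxyphenyl]-2-[3,4-bis(benzyloxy)benzyl]-3-[(triisopropylsilyl)oxy]buta-1,3-dien-1-one, aryl group cis to the ketene-bearing carbon across the C3=C4 bond | O=C=C(Cc1ccc(OCc2ccccc2)c(OCc2ccccc2)c1)/C(O[Si](C(C)C)(C(C)C)C(C)C)=C\c1ccc(OC)c(OCc2ccccc2)c1OC | intermediate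
19 | 6-(benzyloxy)-2-[3,4-bis(benzyloxy)benzyl]-5,7-dimethoxy-3-[(triisopropylsilyl)oxy]naphthalen-1(8aH)-one (racemic) | O=C1C(Cc3ccc(OCc4ccccc4)c(OCc4ccccc4)c3)=C(O[Si](C(C)C)(C(C)C)C(C)C)C=C2C(OC)=C(OCc3ccccc3)C(OC)=CC12 | intermediate
20 | 6-(benzyloxy)-2-[3,4-bis(benzyloxy)benzyl]-5,7-dimethoxy-3-[(triisopropylsilyl)oxy]naphthalen-1-ol | COc1cc2c(O)c(Cc3ccc(OCc4ccccc4)c(OCc4ccccc4)c3)c(O[Si](C(C)C)(C(C)C)C(C)C)cc2c(OC)c1OCc1ccccc1 | intermediate
21 | 6-(benzyloxy)-2-[3,4-bis(benzyloxy)benzyl]-5,7-dimethoxy-3-[(triisopropylsilyl)oxy]naphthalen-1-yl trifluoromethanesulfonate | COc1cc2c(OS(=O)(=O)C(F)(F)F)c(Cc3ccc(OCc4ccccc4)c(OCc4ccccc4)c3)c(O[Si](C(C)C)(C(C)C)C(C)C)cc2c(OC)c1OCc1ccccc1 | intermediate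
22 | 4-bromo-3-methoxyphenol | COc1cc(O)ccc1Br | starting material
23 | 4-(benzyloxy)-1-bromo-2-methoxybenzene | COc1cc(OCc2ccccc2)ccc1Br | intermediate
24 | [4-(benzyloxy)-2-methoxyphenyl]lithium | [Li]c1ccc(OCc2ccccc2)cc1OC | intermediate
25 | lithium [4-(benzyloxy)-2-methoxyphenyl]tri(propan-2-yloxy)borate | [Li+].COc1cc(OCc2ccccc2)ccc1[B-](OC(C)C)(OC(C)C)OC(C)C | intermediate
26 | [4-(benzyloxy)-2-methoxyphenyl]boronic acid | COc1cc(OCc2ccccc2)ccc1B(O)O | intermediate
27 | 6-(benzyloxy)-1-[4-(benzyloxy)-2-methoxyphenyl]-2-[3,4-bis(benzyloxy)benzyl]-5,7-dimethoxy-3-[(triisopropylsilyl)oxy]naphthalene | COc1cc(OCc2ccccc2)ccc1-c1c(Cc2ccc(OCc3ccccc3)c(OCc3ccccc3)c2)c(O[Si](C(C)C)(C(C)C)C(C)C)cc2c(OC)c(OCc3ccccc3)c(OC)cc12 | intermediate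
28 | 6-(benzyloxy)-1-[4-(benzyloxy)-2-methoxyphenyl]-2-[3,4-bis(benzyloxy)benzyl]-5,7-dimethoxynaphthalen-3-ol | COc1cc(OCc2ccccc2)ccc1-c1c(Cc2ccc(OCc3ccccc3)c(OCc3ccccc3)c2)c(O)cc2c(OC)c(OCc3ccccc3)c(OC)cc12 | intermediate
29 | CNP0000244.0, 2-(3,4-dihydroxybenzyl)-1-(4-hydroxy-2-methoxyphenyl)-5,7-dimethoxynaphthalene-3,6-diol | COc1cc(O)ccc1-c1c(Cc2ccc(O)c(O)c2)c(O)cc2c(OC)c(O)c(OC)cc12 | target

**Step count**

Total steps: 15. Longest linear sequence: 9 steps (steps 1, 2, 3, 4, 9, 10, 13, 14, 15). The branch through steps 5, 6, 7, 8 and then 9, 10, 13, 14, 15 is equally long.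

**Steps most likely to fail**

Step 9. The photolysis may stall as the strongly absorbing naphthol accumulates and screens the diazo ketone. The photogenerated carbene may also be diverted into insertion at the neighbouring methoxy group or addition to the alkyne instead of aryl migration. The fallback makes the same arylketene in the dark by dehydrochlorination. It sets out from 8: silver-promoted Wolff rearrangement in aqueous dioxane (PhCO2Ag cat., Et3N; Arndt–Eistert homologation) should give [3-(benzyloxy)-2,4-dimethoxyphenyl]acetic acid F1. Oxalyl chloride with catalytic DMF converts it into [3-(benzyloxy)-2,4-dimethoxyphenyl]acetyl chloride F2. Slow addition of this chloride to 15 and Et3N in toluene at 80 to 110 °C should release ketene 16 by loss of HCl and carry it through 17, 18 and 19 to naphthol 20, where the route is rejoined.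

Step 13. Transmetalation at the crowded palladium centre may be slower than protodeboronation of the electron-rich ortho-alkoxy boronic acid, and aqueous base may hydrolyse the triflate back to the naphthol. The fallback replaces the boron nucleophile by a zinc one under anhydrous conditions. It sets out from bromide 23: bromine–lithium exchange (through 24) and transmetalation with ZnCl2 should give [4-(benzyloxy)-2-methoxyphenyl]zinc chloride F3. Negishi coupling with triflate 21 (Pd(OAc)2, SPhos, THF, 60 °C) should then give 27, where the route is rejoined.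

Step 8. Deprotonation at the doubly activated benzylic-propargylic methylene may compete and isomerize the alkyne to an allene. Oxygen transfer to the acetylide may be incomplete, or the ynolate may silylate at carbon. The fallback builds the ynolate by rearrangement instead of oxidation. It sets out from bromide 11: palladium-catalysed ethoxycarbonylation (CO 1 atm, EtOH, PdCl2(PPh3)2, Et3N) should give ethyl [3,4-bis(benzyloxy)phenyl]acetate F4. Kowalski ester homologation is then stopped at the ynolate stage: addition of LiCHBr2 (from CH2Br2 and lithium 2,2,6,6-tetramethylpiperidide, −78 °C) and treatment with LiN(SiMe3)2 give the lithium enolate of 3-[3,4-bis(benzyloxy)phenyl]-1,1-dibromopropan-2-one F5. Bromine–lithium exchange with n-BuLi and warming trigger the rearrangement to ynolate 14, which is silylated in the same flask with TIPSOTf to give 15, where the route is rejoined.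

**Further compounds**

F1 | step 9 | [3-(benzyloxy)-2,4-dimethoxyphenyl]acetic acid | COc1ccc(CC(=O)O)c(OC)c1OCc1ccccc1
F2 | step 9 | [3-(benzyloxy)-2,4-dimethoxyphenyl]acetyl chloride | COc1ccc(CC(Cl)=O)c(OC)c1OCc1ccccc1
F3 | step 13 | [4-(benzyloxy)-2-methoxyphenyl]zinc chloride | COc1cc(OCc2ccccc2)ccc1[Zn]Cl
F4 | step 8 | ethyl [3,4-bis(benzyloxy)phenyl]acetate | CCOC(=O)Cc1ccc(OCc2ccccc2)c(OCc2ccccc2)c1
F5 | step 8 | lithium enolate of 3-[3,4-bis(benzyloxy)phenyl]-1,1-dibromopropan-2-one | [Li+].[O-]C(Cc1ccc(OCc2ccccc2)c(OCc2ccccc2)c1)=C(Br)Br
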